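## Structural features

The target is a flavone. Benzene ring A is fused through C4a–C8a to the 4-pyranone ring C, and C2 of ring C carries the 4-hydroxyphenyl ring B. Ring A has no hydrogen left: 5-OH, 6-OMe, 7-OH, and at C8 the C2 atom of an N-methylpyrrolidine. That pyrrolidine carbon is the only stereocentre (R) and has no stereogenic neighbour.

The stereocentre is a benzylic amine carbon ortho to the C7 oxygen and to O1 and para to the C5 oxygen. Its C–N bond can therefore ionise (retro-Mannich, ortho-quinone methide, or opening of an N-acylammonium), and the zwitterion of free 7-OH and amine is the most exposed form. Other sensitive points are the three phenols, the 6-OMe group that must survive while both neighbours are unmasked, and the reducible C2=C3 bond.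

The real difficulty is to make the C8–C(pyrrolidine) bond at the most hindered position of a hexasubstituted benzene with control of that single centre, while keeping O1 distinguishable from the C5 oxygen so that ring C can close in one direction only.

The key step uses the fact that C8 and C8a are neighbours carrying a carbon and an oxygen substituent. This is the pattern left when the C and O termini of a nitrone add across an aryne, and the C7 oxygen beside that triple bond decides which terminus goes where.

## Logic of the disconnections

**26 ⇒ 25.** The three O–CH2Ar bonds (at the C5, C7 and C4′ oxygens) are cut. The free phenols are incompatible with the bases, Lewis acids and radicals used earlier, and a free 7-OH would activate the benzylic C–N bond. The gain is a neutral, non-zwitterionic precursor. The demand is a hydrogenolysis that spares C2=C3, the benzylic C–N bond and the 6-OMe group.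

**25 ⇒ 22 + 23 (through 24).** O1–C2 and C2–C3 of ring C are cut, the β-diketone retron of a flavone. Ring B and C2 leave as 23, and an ortho-hydroxy aryl methyl ketone remains. The demand is that only the C8a oxygen is free in 22, so that cyclodehydration of 24 has one outcome, and that C-aroylation outruns acylation of the tertiary amine.

**22 ⇒ 19.** The C4a–C4 bond is cut. C4a is the only unsubstituted ring A carbon and lies ortho or para to three oxygens, so electrophilic acetylation can only go there (through 20 and 21). The gain is a ring A without carbonyl. The demand is an acetylation mild enough for the benzyl-type ethers and the C–N bond.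

**19 ⇒ 17 (through 18).** The N–CH3 bond is cut and N is reconnected to the C8a oxygen. This ties phenol and amine into an isoxazolidine, the retron of a nitrone cycloaddition, and it explains why the C8a oxygen is free in 19 while the other ring A oxygens are masked. The demand is an N–O reduction that leaves benzylic ethers alone, and a methylation in which formaldehyde does not attack C4a.

**17 ⇒ 14 (through 16 and 15).** A C–O bond is added at the pyrrolidine carbon next to the benzylic centre. This oxygen is the control element of the key step and links the new stereocentre to a purchased one. The demand is a deoxygenation that passes through neither a cation nor a carbonyl next to the benzylic centre, hence a radical.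

**14 ⇒ 8 + 12 (through 13).** C8–C(pyrrolidine) and C8a–O are cut together. The hexasubstituted arene falls into a pentasubstituted aryne precursor and a five-membered nitrone of similar size. The demand is threefold: regiocontrol by the C7 ether, facial control by the silyloxy group, and fluoride that attacks the SiMe3 group but not the silyl ether.

**8 ⇒ 5 ⇒ 4.** The C–Si and O–S bonds are cut (through 7 and 6), then C–Br. An ortho-silyl aryl triflate releases its aryne under neutral fluoride conditions that a nitrone tolerates, and it comes from an ortho-bromophenol by retro-Brook shift. Phenol 4 is symmetrical about its O–C1···C4 axis, so bromination has a single outcome. The demand is bromine–lithium exchange faster than benzylic deprotonation.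

**4 ⇒ 2 ⇒ 1.** The phenolic C–O bond is cut (through the C–B bond of 3), then two O–CH2Ar bonds. The carbon meta to both ether oxygens cannot be reached by electrophilic substitution but is the only C–H without an ortho neighbour, which is what a sterically governed iridium borylation selects. This is why the ring A ethers are 4-methylbenzyl: every C–H of such a ring has an ortho substituent, whereas a plain benzyl group would offer three unhindered C–H bonds.

**12 ⇒ 10 ⇒ 9.** The nitrone is taken back to the amine oxidation level (through 11) and the O–Si bond is cut. The stereocentre is bought in 9. A silyl ether goes on without N-protection and comes off with fluoride. The demand is dehydrogenation towards the carbon next to the oxygenated carbon.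

## Other disconnections considered

**Alternative 1:** The cut is inside the pyrrolidine at N–C2 and C2–C3, with C3=C4 to follow by metathesis.
- Forward: the 8-formylflavone A1, N-methylprop-2-en-1-amine A3 and dibutyl ethenylboronate A4 would combine in a Petasis borono-Mannich reaction under a chiral biphenol to give A2. Ring-closing metathesis (second-generation Grubbs catalyst, RuCl2(=CHPh)(PCy3)(H2IMes)) and hydrogenation of the 3-pyrroline would finish.
- In favour: it works on an intact flavone, so ring A is never built or differentiated. A1 should be accessible because C8 is the only free ring A position. The 7-OH beside the aldehyde is the activating group a Petasis reaction needs. N-methyl is present from the start and nothing has to be deoxygenated.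
- Against: the same 7-OH binds boron and should drive an uncatalysed racemic pathway that the chiral diol must outrun, and three phenols and the chromone carbonyl compete for boron. A2 is an ortho-hydroxybenzylamine with an allylic C–N bond, the most ionisable form of this centre. It must then survive a ruthenium alkylidene that the amine inhibits, and a hydrogenation that may touch neither C2=C3 nor the C–N bond.
- Comparison: step economy is clearly better than in the chosen plan, and avoiding the ring C annulation is also better. Convergence is equal. Stereocontrol is weaker, since it is catalyst against background and not a covalently attached control group. The lability of the final amine is equal.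

**Alternative 2:** The cut goes through ring A at C7–C8, C8a–C4a and C6–C7.
- Forward: heating cyclobutenone A6 with the D-proline-derived siloxyalkyne A5 would open A6 to a vinylketene, which adds (2+2) to the ynol ether; a second electrocyclic opening and 6π closure would give phenol A7.
- In favour: the stereocentre is bought, which is equal to or better than any selective step. The position of the pyrrolidine between two oxygens follows from the mechanism, so there is no aryne regiochemistry to control (better). The nitrogen is a carbamate, which makes the benzylic C–N bond far less ionisable than the amine of the chosen plan (better). No deoxygenation is needed.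
- Against: A5 must be made by ynolate homologation of a proline ester under excess strong base at a centre α to the ester, where enolisation would erode the configuration. A6 is a sensitive, non-commercial cyclobutenone. A7 has the 7-OH free and O1 silylated, the reverse of what ring C needs, so protecting-group steps are added. The C5 ethyl ether must later be told from the C6 methyl ether, and the carbamate must be reduced to N-methyl before the chromone exists.
- Comparison: the C4a acylation and ring C annulation remain as in the chosen plan (equal). The step count is comparable or somewhat higher.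

**Alternative 3:** The cut is N–C2 only.
- Forward: a chiral phosphoric acid would protonate the styrene-type double bond of the 8-alkenyl-7-hydroxyflavone A8 through the 7-OH, giving an ortho-quinone methide paired with the chiral phosphate. The carbamate nitrogen would add to the benzylic carbon in a 5-exo closure to give A9. Carbamate removal and reductive methylation would follow.
- In favour: one bond, late stage, catalytic in chirality, and A8 should come from C8 halogenation and cross-coupling of a flavone. Step economy is better than in the chosen plan. The product is a carbamate, more robust than the amine (better). No aryne regiochemistry and no deoxygenation arise.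
- Against: the 7-OH of a flavone is a vinylogous acid conjugated with C4=O, so ring A is a poor donor and the quinone methide should be harder to form than from a simple ortho-vinylphenol. Stronger acid or heat would also favour re-ionisation of the new C–N bond, so enantiomeric purity could erode with time. The catalyst must organise an ion pair in a substrate with three phenols and a carbonyl.
- Comparison: step economy and robustness of the product are better. Predictability of stereocontrol is lower than for the anti addition to a nitrone that carries its own control group.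

Key step: step 7

Remarks on the chemistry (assumptions):
- A nitrone drawn as [O-][N+]1=C[C@H](OR)CC1 carries its oxygen substituent beside the nitrone carbon and is a (4R)-4-substituted 3,4-dihydro-2H-pyrrole 1-oxide (a 3-substituted 1-pyrroline N-oxide); a 3-locant in the dihydro-2H-pyrrole name would denote the useless regioisomer.
- The nitrone oxygen is carried as a tri(propan-2-yl)silyl ether, not a tert-butyl ether: it needs no N-protection to install, is expected to survive CsF in MeCN, and is removed by fluoride, not by strong acid, which would endanger the benzylic C–N bond.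
- The ring A ethers are 4-methylbenzyl (see the paragraph 4 ⇒ 2 ⇒ 1); ring B keeps a plain benzyl ether.
- It is assumed that the minor regioisomeric nitrone of step 6 and any minor isomer of step 7 can be removed by chromatography; equivalents and temperatures are proposals.

Step 1
Reactants: 1 2-methoxybenzene-1,3-diol
Product: 2 2-methoxy-1,3-bis[(4-methylphenyl)methoxy]benzene
Conditions: 4-MeC6H4CH2Br (2.2 equiv), K2CO3 (3 equiv), DMF, 60 °C
Reagents that add atoms: 4-methylbenzyl bromide, Cc1ccc(CBr)cc1
Why: Williamson etherification of both phenols; the hindered central methoxy group is untouched and no C-alkylation is expected with carbonate in DMF.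

Step 2
Reactants: 2 2-methoxy-1,3-bis[(4-methylphenyl)methoxy]benzene
Product: 4 4-methoxy-3,5-bis[(4-methylphenyl)methoxy]phenol, via arylboronic pinacol ester 3 (not isolated)
Conditions: [Ir(OMe)(cod)]2 (1.5 mol%), 4,4′-di-tert-butyl-2,2′-bipyridine (3 mol%), B2pin2 (0.7 equiv), THF, 70 °C; then KHSO5 (as 2KHSO5·KHSO4·K2SO4), acetone/H2O, 0 °C
Reagents that add atoms: potassium peroxymonosulfate, [K+].[O-]S(=O)(=O)OO (the new oxygen); bis(pinacolato)diboron, CC1(C)OB(OC1(C)C)B1OC(C)(C)C(C)(C)O1 (boron of 3 only)
Why: Sterically governed iridium C–H borylation followed by one-pot oxidation of the C–B bond; the C–H meta to both ethers is the only one in 2 without an ortho substituent, since every C–H of the 4-methylbenzyl rings has one.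

Step 3
Reactants: 4 4-methoxy-3,5-bis[(4-methylphenyl)methoxy]phenol
Product: 5 2-bromo-4-methoxy-3,5-bis[(4-methylphenyl)methoxy]phenol
Conditions: NBS (1.0 equiv), CH2Cl2, −30 to 0 °C, dark
Reagents that add atoms: N-bromosuccinimide, O=C1CCC(=O)N1Br
Why: Electrophilic bromination ortho to the phenol; the para position is blocked and the two ortho positions are equivalent, so one equivalent of reagent in the cold should stop at the monobromide.

Step 4
Reactants: 5 2-bromo-4-methoxy-3,5-bis[(4-methylphenyl)methoxy]phenol
Product: 8 4-methoxy-3,5-bis[(4-methylphenyl)methoxy]-2-(trimethylsilyl)phenyl trifluoromethanesulfonate, via trimethylsilyl ether 6 (not isolated), via lithium 2-silylphenolate 7 (not isolated)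
Conditions: (Me3Si)2NH, THF, 65 °C, then evaporate; n-BuLi (1.1 equiv), THF, −78 °C; Tf2O (1.2 equiv), −78 °C to rt
Reagents that add atoms: hexamethyldisilazane, C[Si](C)(C)N[Si](C)(C)C; trifluoromethanesulfonic anhydride, O=S(=O)(OS(=O)(=O)C(F)(F)F)C(F)(F)F
Why: O-silylation, bromine–lithium exchange, 1,3 O-to-C silyl shift (retro-Brook) and triflation of the phenolate, the standard one-pot route to ortho-silyl aryl triflates; exchange at −78 °C should be much faster than benzylic deprotonation.

Step 5
Reactants: 9 (3R)-pyrrolidin-3-ol
Product: 10 (3R)-3-{[tri(propan-2-yl)silyl]oxy}pyrrolidine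
Conditions: i-Pr3SiCl (1.1 equiv), imidazole (2.5 equiv), DMF, 0 °C to rt; aq. NaHCO3 work-up
Reagents that add atoms: chlorotri(propan-2-yl)silane, CC(C)[Si](Cl)(C(C)C)C(C)C
Why: O-silylation of an amino alcohol; a bulky silyl chloride reacts slowly at nitrogen and any N–Si bond hydrolyses on work-up, and the stereocentre is not involved.

Step 6
Reactants: 10 (3R)-3-{[tri(propan-2-yl)silyl]oxy}pyrrolidine
Product: 12 (4R)-4-{[tri(propan-2-yl)silyl]oxy}-3,4-dihydro-2H-pyrrole 1-oxide, via N-hydroxypyrrolidine 11 (not isolated)
Conditions: Na2WO4·2H2O (5 mol%), H2O2·urea (2.5 equiv), MeOH, 0 °C to rt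
Reagents that add atoms: hydrogen peroxide (as its urea adduct), OO
Why: Tungstate-catalysed oxidation of a secondary amine to the nitrone through the hydroxylamine; in 3-oxygenated N-hydroxypyrrolidines the ring hydrogen antiperiplanar to the C–O bond is removed preferentially, which should place C=N next to the silyloxy carbon, and the stereocentre is not touched.

Step 7
Reactants: 8 4-methoxy-3,5-bis[(4-methylphenyl)methoxy]-2-(trimethylsilyl)phenyl trifluoromethanesulfonate; 12 (4R)-4-{[tri(propan-2-yl)silyl]oxy}-3,4-dihydro-2H-pyrrole 1-oxide
Product: 14 (1R,9bS)-8-methoxy-7,9-bis[(4-methylphenyl)methoxy]-1-{[tri(propan-2-yl)silyl]oxy}-1,2,3,9b-tetrahydrobenzo[d]pyrrolo[1,2-b][1,2]oxazole, via aryne 13 (not isolated)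
Conditions: CsF (3 equiv), MeCN, 0 °C to rt; 8 (1.3 equiv) added slowly to 12
Reagents that add atoms: none
Why: Fluoride attacks the SiMe3 group of 8 and triflate leaves, giving aryne 13 whose triple bond joins the future C8 (former silyl carbon) and C8a (former triflate carbon). The ether oxygen on the carbon next to C8 withdraws inductively and distorts the aryne, so the nucleophilic nitrone oxygen should attack the remote terminus C8a, and the negative charge developing at C8 beside that oxygen then bonds to the nitrone carbon. The closest known reaction is the aryne–nitrone (3+2) cycloaddition to 2,3-dihydro-1,2-benzisoxazoles, with the regiochemistry known for 3-alkoxyarynes. The isoxazolidine ring closes in this asynchronous cycloaddition, which forms the C8a–O and C8–C bonds in one step. The new stereocentre C9b is set by approach of the aryne to the C=N face anti to the bulky silyloxy group on the adjacent carbon, which should give the trans (1R,9bS) adduct with the existing centre unchanged. The step needs regioselectivity (secured by the ether beside the triple bond), facial selectivity (secured by the silyloxy group) and selective fluoride attack at SiMe3 (secured by the bulk of the tri(propan-2-yl)silyl ether and the low solubility of CsF in MeCN). Slow addition of 8 keeps the aryne dilute so that it meets the nitrone before it can react with itself.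

Step 8
Reactants: 14 (1R,9bS)-8-methoxy-7,9-bis[(4-methylphenyl)methoxy]-1-{[tri(propan-2-yl)silyl]oxy}-1,2,3,9b-tetrahydrobenzo[d]pyrrolo[1,2-b][1,2]oxazole
Product: 15 (1R,9bS)-8-methoxy-7,9-bis[(4-methylphenyl)methoxy]-1,2,3,9b-tetrahydrobenzo[d]pyrrolo[1,2-b][1,2]oxazol-1-ol
Conditions: Bu4NF (1.5 equiv), THF, 0 °C to rt
Reagents that add atoms: none
Why: Fluoride cleavage of a secondary silyl ether under non-acidic conditions; aryl ethers and the N–O bond should be inert.

Step 9
Reactants: 15 (1R,9bS)-8-methoxy-7,9-bis[(4-methylphenyl)methoxy]-1,2,3,9b-tetrahydrobenzo[d]pyrrolo[1,2-b][1,2]oxazol-1-ol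
Product: 16 O-[(1R,9bS)-8-methoxy-7,9-bis[(4-methylphenyl)methoxy]-1,2,3,9b-tetrahydrobenzo[d]pyrrolo[1,2-b][1,2]oxazol-1-yl] 1H-imidazole-1-carbothioate
Conditions: 1,1′-thiocarbonyldiimidazole (1.5 equiv), DMAP (0.2 equiv), CH2Cl2, 40 °C
Reagents that add atoms: 1,1′-thiocarbonyldiimidazole, S=C(n1ccnc1)n1ccnc1
Why: Thioacylation of the only hydroxyl group; at this stage the nitrogen is a weakly nucleophilic N,O-disubstituted hydroxylamine and there is no free phenol, so no competing site exists.

Step 10
Reactants: 16 O-[(1R,9bS)-8-methoxy-7,9-bis[(4-methylphenyl)methoxy]-1,2,3,9b-tetrahydrobenzo[d]pyrrolo[1,2-b][1,2]oxazol-1-yl] 1H-imidazole-1-carbothioate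
Product: 17 (9bR)-8-methoxy-7,9-bis[(4-methylphenyl)methoxy]-1,2,3,9b-tetrahydrobenzo[d]pyrrolo[1,2-b][1,2]oxazole
Conditions: (Me3Si)3SiH (1.5 equiv), AIBN (0.2 equiv), toluene, 80 °C
Reagents that add atoms: none
Why: Barton–McCombie deoxygenation with a tin-free silane; the radical forms at C1 only, so C9b keeps its configuration (the descriptor changes from S to R only because the priorities change).

Step 11
Reactants: 17 (9bR)-8-methoxy-7,9-bis[(4-methylphenyl)methoxy]-1,2,3,9b-tetrahydrobenzo[d]pyrrolo[1,2-b][1,2]oxazole
Product: 19 4-methoxy-3,5-bis[(4-methylphenyl)methoxy]-2-[(2R)-1-methylpyrrolidin-2-yl]phenol, via secondary amine 18 (not isolated)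
Conditions: Zn dust, AcOH/THF (1:4), 0 °C to rt; filter; then aq. CH2O (1.5 equiv), NaBH(OAc)3 (2 equiv), 0 °C to rt
Reagents that add atoms: formaldehyde, C=O
Why: Reductive cleavage of the weak N–O(aryl) bond by zinc, then reductive amination of the secondary amine with formaldehyde; hydride is present from the start so the iminium ion is reduced before formaldehyde can attack the free ring position, and no N-alkoxyammonium salt is ever formed at the ionisable benzylic carbon.

Step 12
Reactants: 19 4-methoxy-3,5-bis[(4-methylphenyl)methoxy]-2-[(2R)-1-methylpyrrolidin-2-yl]phenol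
Product: 22 1-{2-hydroxy-5-methoxy-4,6-bis[(4-methylphenyl)methoxy]-3-[(2R)-1-methylpyrrolidin-2-yl]phenyl}ethan-1-one, via aryl acetate 20 (not isolated), via acetoxy ketone 21 (not isolated)
Conditions: BF3·OEt2 (4 equiv), CH2Cl2, −20 °C, then Ac2O (2.5 equiv), −20 to 0 °C; then K2CO3, MeOH, rt
Reagents that add atoms: acetic anhydride, CC(=O)OC(C)=O
Why: Friedel–Crafts acetylation at the only free ring position, which is ortho or para to three oxygens, followed by methanolysis of the aryl acetate; BF3 added first ties up the amine so that it is not acylated, and this acylation is precedented for electron-rich arenes carrying an N-methyl cyclic amine.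

Step 13
Reactants: 22 1-{2-hydroxy-5-methoxy-4,6-bis[(4-methylphenyl)methoxy]-3-[(2R)-1-methylpyrrolidin-2-yl]phenyl}ethan-1-one; 23 4-(benzyloxy)benzoyl chloride
Product: 25 2-[4-(benzyloxy)phenyl]-6-methoxy-5,7-bis[(4-methylphenyl)methoxy]-8-[(2R)-1-methylpyrrolidin-2-yl]-4H-chromen-4-one, via diketone 24 (not isolated)
Conditions: LiN(SiMe3)2 (3.5 equiv), THF, −78 °C; 23 (1.1 equiv), −78 °C to rt; aq. NH4Cl; then H2SO4 (2 equiv), AcOH, 50 °C
Reagents that add atoms: none
Why: One-pot variant of the Baker–Venkataraman sequence: the lithium phenolate–enolate is aroylated (any O-aroyl ester rearranges under the excess base) to the β-diketone, and acid cyclodehydration onto the only free phenol closes ring C; the benzylic C–H is far too weakly acidic for the amide base, so the stereocentre is safe.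

Step 14
Reactants: 25 2-[4-(benzyloxy)phenyl]-6-methoxy-5,7-bis[(4-methylphenyl)methoxy]-8-[(2R)-1-methylpyrrolidin-2-yl]-4H-chromen-4-one
Product: 26 5,7-dihydroxy-2-(4-hydroxyphenyl)-6-methoxy-8-[(2R)-1-methylpyrrolidin-2-yl]-4H-chromen-4-one
Conditions: H2 (1 atm), 10% Pd/C, THF/MeOH, rt
Reagents that add atoms: none
Why: Hydrogenolysis of three aryl benzyl-type ethers under neutral conditions; the methyl ether is inert, and the chromone double bond and the hindered tertiary benzylic C–N bond should react much more slowly than O-benzyl groups.

Compound list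

1 | 2-methoxybenzene-1,3-diol | COc1c(O)cccc1O | starting material
2 | 2-methoxy-1,3-bis[(4-methylphenyl)methoxy]benzene | COc1c(OCc2ccc(C)cc2)cccc1OCc1ccc(C)cc1 | intermediate
3 | 2-{4-methoxy-3,5-bis[(4-methylphenyl)methoxy]phenyl}-4,4,5,5-tetramethyl-1,3,2-dioxaborolane | COc1c(OCc2ccc(C)cc2)cc(B2OC(C)(C)C(C)(C)O2)cc1OCc1ccc(C)cc1 | intermediate (not isolated)
4 | 4-methoxy-3,5-bis[(4-methylphenyl)methoxy]phenol | COc1c(OCc2ccc(C)cc2)cc(O)cc1OCc1ccc(C)cc1 | intermediate
5 | 2-bromo-4-methoxy-3,5-bis[(4-methylphenyl)methoxy]phenol | COc1c(OCc2ccc(C)cc2)cc(O)c(Br)c1OCc1ccc(C)cc1 | intermediate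
6 | {2-bromo-4-methoxy-3,5-bis[(4-methylphenyl)methoxy]phenoxy}(trimethyl)silane | COc1c(OCc2ccc(C)cc2)cc(O[Si](C)(C)C)c(Br)c1OCc1ccc(C)cc1 | intermediate (not isolated)
7 | lithium 4-methoxy-3,5-bis[(4-methylphenyl)methoxy]-2-(trimethylsilyl)phenolate | [Li+].COc1c(OCc2ccc(C)cc2)cc([O-])c([Si](C)(C)C)c1OCc1ccc(C)cc1 | intermediate (not isolated)
8 | 4-methoxy-3,5-bis[(4-methylphenyl)methoxy]-2-(trimethylsilyl)phenyl trifluoromethanesulfonate | COc1c(OCc2ccc(C)cc2)cc(OS(=O)(=O)C(F)(F)F)c([Si](C)(C)C)c1OCc1ccc(C)cc1 | intermediate (aryne precursor of the key step)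
9 | (3R)-pyrrolidin-3-ol | O[C@@H]1CCNC1 | starting material
10 | (3R)-3-{[tri(propan-2-yl)silyl]oxy}pyrrolidine | CC(C)[Si](O[C@@H]1CCNC1)(C(C)C)C(C)C | intermediate
11 | (3R)-3-{[tri(propan-2-yl)silyl]oxy}pyrrolidin-1-ol | CC(C)[Si](O[C@@H]1CCN(O)C1)(C(C)C)C(C)C | intermediate (not isolated)
12 | (4R)-4-{[tri(propan-2-yl)silyl]oxy}-3,4-dihydro-2H-pyrrole 1-oxide | [O-][N+]1=C[C@H](O[Si](C(C)C)(C(C)C)C(C)C)CC1 | intermediate (nitrone of the key step)
13 | 1,2-didehydro-4-methoxy-3,5-bis[(4-methylphenyl)methoxy]benzene (the aryne) | COC1=C(OCc2ccc(C)cc2)C#CC=C1OCc1ccc(C)cc1 | intermediate (not isolated)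
14 | (1R,9bS)-8-methoxy-7,9-bis[(4-methylphenyl)methoxy]-1-{[tri(propan-2-yl)silyl]oxy}-1,2,3,9b-tetrahydrobenzo[d]pyrrolo[1,2-b][1,2]oxazole (N4–O5 isoxazolidine; C9b benzylic ring-fusion carbon; aryl and silyloxy trans) | COc1c(OCc2ccc(C)cc2)c2c(cc1OCc1ccc(C)cc1)ON1CC[C@@H](O[Si](C(C)C)(C(C)C)C(C)C)[C@H]21 | intermediate (product of the key step)
15 | (1R,9bS)-8-methoxy-7,9-bis[(4-methylphenyl)methoxy]-1,2,3,9b-tetrahydrobenzo[d]pyrrolo[1,2-b][1,2]oxazol-1-ol | COc1c(OCc2ccc(C)cc2)c2c(cc1OCc1ccc(C)cc1)ON1CC[C@@H](O)[C@H]21 | intermediate
16 | O-[(1R,9bS)-8-methoxy-7,9-bis[(4-methylphenyl)methoxy]-1,2,3,9b-tetrahydrobenzo[d]pyrrolo[1,2-b][1,2]oxazol-1-yl] 1H-imidazole-1-carbothioate | COc1c(OCc2ccc(C)cc2)c2c(cc1OCc1ccc(C)cc1)ON1CC[C@@H](OC(=S)n3ccnc3)[C@H]21 | intermediate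
17 | (9bR)-8-methoxy-7,9-bis[(4-methylphenyl)methoxy]-1,2,3,9b-tetrahydrobenzo[d]pyrrolo[1,2-b][1,2]oxazole | COc1c(OCc2ccc(C)cc2)c2c(cc1OCc1ccc(C)cc1)ON1CCC[C@H]21 | intermediate
18 | 4-methoxy-3,5-bis[(4-methylphenyl)methoxy]-2-[(2R)-pyrrolidin-2-yl]phenol | COc1c(OCc2ccc(C)cc2)cc(O)c([C@H]2CCCN2)c1OCc1ccc(C)cc1 | intermediate (not isolated)
19 | 4-methoxy-3,5-bis[(4-methylphenyl)methoxy]-2-[(2R)-1-methylpyrrolidin-2-yl]phenol | COc1c(OCc2ccc(C)cc2)cc(O)c([C@H]2CCCN2C)c1OCc1ccc(C)cc1 | intermediate
20 | 4-methoxy-3,5-bis[(4-methylphenyl)methoxy]-2-[(2R)-1-methylpyrrolidin-2-yl]phenyl acetate | COc1c(OCc2ccc(C)cc2)cc(OC(C)=O)c([C@H]2CCCN2C)c1OCc1ccc(C)cc1 | intermediate (not isolated)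
21 | 2-acetyl-4-methoxy-3,5-bis[(4-methylphenyl)methoxy]-6-[(2R)-1-methylpyrrolidin-2-yl]phenyl acetate | COc1c(OCc2ccc(C)cc2)c(C(C)=O)c(OC(C)=O)c([C@H]2CCCN2C)c1OCc1ccc(C)cc1 | intermediate (not isolated)
22 | 1-{2-hydroxy-5-methoxy-4,6-bis[(4-methylphenyl)methoxy]-3-[(2R)-1-methylpyrrolidin-2-yl]phenyl}ethan-1-one | COc1c(OCc2ccc(C)cc2)c(C(C)=O)c(O)c([C@H]2CCCN2C)c1OCc1ccc(C)cc1 | intermediate
23 | 4-(benzyloxy)benzoyl chloride | O=C(Cl)c1ccc(OCc2ccccc2)cc1 | starting material
24 | 1-[4-(benzyloxy)phenyl]-3-{2-hydroxy-5-methoxy-4,6-bis[(4-methylphenyl)methoxy]-3-[(2R)-1-methylpyrrolidin-2-yl]phenyl}propane-1,3-dione | COc1c(OCc2ccc(C)cc2)c(C(=O)CC(=O)c2ccc(OCc3ccccc3)cc2)c(O)c([C@H]2CCCN2C)c1OCc1ccc(C)cc1 | intermediate (not isolated)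
25 | 2-[4-(benzyloxy)phenyl]-6-methoxy-5,7-bis[(4-methylphenyl)methoxy]-8-[(2R)-1-methylpyrrolidin-2-yl]-4H-chromen-4-one | COc1c(OCc2ccc(C)cc2)c([C@H]2CCCN2C)c2oc(-c3ccc(OCc4ccccc4)cc3)cc(=O)c2c1OCc1ccc(C)cc1 | intermediate
26 | 5,7-dihydroxy-2-(4-hydroxyphenyl)-6-methoxy-8-[(2R)-1-methylpyrrolidin-2-yl]-4H-chromen-4-one | COc1c(O)c([C@H]2CCCN2C)c2oc(-c3ccc(O)cc3)cc(=O)c2c1O | target

Total step count: 14. Longest linear sequence: 12 steps (steps 1–4 and 7–14, from 1); the nitrone branch (steps 5 and 6) joins at step 7.

Steps least certain to work

**Step 7 (key step).** Several things could go wrong: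
- Regiocontrol could erode, because the nitrone carbon with its neighbouring silyloxy group must bond to the aryne carbon that lies beside an ether, and this steric demand opposes the electronic preference.
- Facial selectivity could be poor, since aryne cycloadditions have early transition states.
- Basic fluoride could partly remove the silyl ether or slowly epimerise the nitrone at the carbon α to C=N.
- The aryne could be consumed by self-reaction.

Fallback (aryl-metal addition to a sulfinyl imine in place of the cycloaddition), from 5 back to 18:
- The phenol of 5 would be capped (MOMCl, i-Pr2NEt) as 2-bromo-4-methoxy-1-(methoxymethoxy)-3,5-bis[(4-methylphenyl)methoxy]benzene F1.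
- Bromine–lithium exchange (n-BuLi, −78 °C) and transmetalation (MgBr2·OEt2) would give an arylmagnesium reagent. It would be added in toluene to (R)-N-[(1E)-4-chlorobutylidene]-2-methylpropane-2-sulfinamide F2, made from 4-chlorobutanal and (R)-2-methylpropane-2-sulfinamide with CuSO4.
- The magnesium-chelated chair transition state is expected to give (R)-N-[(1R)-4-chloro-1-{3-methoxy-6-(methoxymethoxy)-2,4-bis[(4-methylphenyl)methoxy]phenyl}butyl]-2-methylpropane-2-sulfinamide F3. This sense follows from the transition-state model and would need confirmation; the enantiomeric auxiliary would be used if it proved opposite.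
- KN(SiMe3)2 would close the ring by N-alkylation to (2R)-2-{3-methoxy-6-(methoxymethoxy)-2,4-bis[(4-methylphenyl)methoxy]phenyl}-1-[(R)-2-methylpropane-2-sulfinyl]pyrrolidine F4.
- HCl in MeOH would remove the sulfinyl and methoxymethyl groups to give 18, which re-enters step 11 at the methylation stage.

**Step 10.** The C1 radical could be diverted by a 1,2-aryl (neophyl-type) shift from C9b, which would give a nitrogen-stabilised radical, or the weak N–O bond could fragment at 80 °C.

Fallback (polar hydride displacement), from 15 back to 17: MsCl and Et3N would give (1R,9bS)-8-methoxy-7,9-bis[(4-methylphenyl)methoxy]-1,2,3,9b-tetrahydrobenzo[d]pyrrolo[1,2-b][1,2]oxazol-1-yl methanesulfonate F5. LiBHEt3 in THF would displace the sulfonate by SN2 at a carbon that does not remain stereogenic, giving 17. If the hydride also cleaved N–O, the product would be 18, the next intermediate in any case.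

**Step 12.** The Lewis acid and acylating medium could strip a benzyl-type ether (especially the twisted one beside the pyrrolidine), the benzylic C–N bond could ionise with loss of configuration, or C-acylation could stall because the boron-complexed ammonium group deactivates the ring.

Fallback (acid-free annulation that by-passes 22 and 24), from 19 back to 25: 19 as its trifluoroacetate salt would be iodinated with N-iodosuccinimide in MeCN at the only free position to give 2-iodo-4-methoxy-3,5-bis[(4-methylphenyl)methoxy]-6-[(2R)-1-methylpyrrolidin-2-yl]phenol F6. Carbonylative Sonogashira coupling with commercial 1-(benzyloxy)-4-ethynylbenzene (PdCl2(dppf), CO at 1 atm, Et2NH, 60 °C) and amine-mediated 6-endo closure of the ynone would give 25.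

**Step 13.** The aroyl chloride could acylate the tertiary amine, and chloride could then open the pyrrolidine at the benzylic carbon. The acid stage could also remove the ether at the C5 oxygen before ring closure, which would allow closure in the wrong direction.

Fallback (chalcone route without an acylating agent), from 22 back to 25: Claisen–Schmidt condensation with 4-(benzyloxy)benzaldehyde (KOH, EtOH, rt) would give (2E)-3-[4-(benzyloxy)phenyl]-1-{2-hydroxy-5-methoxy-4,6-bis[(4-methylphenyl)methoxy]-3-[(2R)-1-methylpyrrolidin-2-yl]phenyl}prop-2-en-1-one F7. Oxidative cyclisation (catalytic I2, DMSO, 110 °C, amine held as its camphorsulfonate salt) would give 25.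

**Step 14.** The hydrogenation could over-reduce C2=C3, hydrogenolyse the benzylic C–N bond, or be slowed by the amine. The product could also lose configuration through its zwitterion (ortho-quinone methide pathway) if kept warm as the free base; cold work-up and storage as a salt are advised.

Fallback (Lewis-acid dealkylation in place of hydrogenolysis), from 25 directly to 26: BCl3 with pentamethylbenzene as cation scavenger in CH2Cl2 at −78 °C, quenched with MeOH. The low temperature is meant to spare the methyl ether. This fallback makes no new compound (F0).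

Further compounds

F1 | step 7 | 2-bromo-4-methoxy-1-(methoxymethoxy)-3,5-bis[(4-methylphenyl)methoxy]benzene | COCOc1cc(OCc2ccc(C)cc2)c(OC)c(OCc2ccc(C)cc2)c1Br
F2 | step 7 | (R)-N-[(1E)-4-chlorobutylidene]-2-methylpropane-2-sulfinamide | CC(C)(C)[S@@](=O)/N=C/CCCCl
F3 | step 7 | (R)-N-[(1R)-4-chloro-1-{3-methoxy-6-(methoxymethoxy)-2,4-bis[(4-methylphenyl)methoxy]phenyl}butyl]-2-methylpropane-2-sulfinamide | CC(C)(C)[S@@](=O)N[C@H](CCCCl)c1c(OCOC)cc(OCc2ccc(C)cc2)c(OC)c1OCc1ccc(C)cc1
F4 | step 7 | (2R)-2-{3-methoxy-6-(methoxymethoxy)-2,4-bis[(4-methylphenyl)methoxy]phenyl}-1-[(R)-2-methylpropane-2-sulfinyl]pyrrolidine | CC(C)(C)[S@@](=O)N1CCC[C@@H]1c1c(OCOC)cc(OCc2ccc(C)cc2)c(OC)c1OCc1ccc(C)cc1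
F5 | step 10 | (1R,9bS)-8-methoxy-7,9-bis[(4-methylphenyl)methoxy]-1,2,3,9b-tetrahydrobenzo[d]pyrrolo[1,2-b][1,2]oxazol-1-yl methanesulfonate | COc1c(OCc2ccc(C)cc2)c2c(cc1OCc1ccc(C)cc1)ON1CC[C@@H](OS(C)(=O)=O)[C@H]21
F6 | step 12 | 2-iodo-4-methoxy-3,5-bis[(4-methylphenyl)methoxy]-6-[(2R)-1-methylpyrrolidin-2-yl]phenol | COc1c(OCc2ccc(C)cc2)c(I)c(O)c([C@H]2CCCN2C)c1OCc1ccc(C)cc1
F7 | step 13 | (2E)-3-[4-(benzyloxy)phenyl]-1-{2-hydroxy-5-methoxy-4,6-bis[(4-methylphenyl)methoxy]-3-[(2R)-1-methylpyrrolidin-2-yl]phenyl}prop-2-en-1-one | COc1c(OCc2ccc(C)cc2)c(C(=O)/C=C/c2ccc(OCc3ccccc3)cc2)c(O)c([C@H]2CCCN2C)c1OCc1ccc(C)cc1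
F0 | step 14 | none | none
A1 | alternative 1 | 5,7-dihydroxy-2-(4-hydroxyphenyl)-6-methoxy-4-oxo-4H-chromene-8-carbaldehyde | COc1c(O)c(C=O)c2oc(-c3ccc(O)cc3)cc(=O)c2c1O
A2 | alternative 1 | 5,7-dihydroxy-2-(4-hydroxyphenyl)-6-methoxy-8-{(1R)-1-[methyl(prop-2-en-1-yl)amino]prop-2-en-1-yl}-4H-chromen-4-one | COc1c(O)c([C@H](N(C)CC=C)C=C)c2oc(-c3ccc(O)cc3)cc(=O)c2c1O
A3 | alternative 1 | N-methylprop-2-en-1-amine | C=CCNC
A4 | alternative 1 | dibutyl ethenylboronate | C=CB(OCCCC)OCCCC
A5 | alternative 2 | tert-butyl (2R)-2-({[tri(propan-2-yl)silyl]oxy}ethynyl)pyrrolidine-1-carboxylate | CC(C)[Si](OC#C[C@H]1CCCN1C(=O)OC(C)(C)C)(C(C)C)C(C)C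
A6 | alternative 2 | 3-ethoxy-4-methoxycyclobut-2-en-1-one (racemic) | CCOC1=CC(=O)C1OC
A7 | alternative 2 | tert-butyl (2R)-2-{4-ethoxy-2-hydroxy-3-methoxy-6-[tri(propan-2-yl)silyloxy]phenyl}pyrrolidine-1-carboxylate | CCOc1cc(O[Si](C(C)C)(C(C)C)C(C)C)c([C@H]2CCCN2C(=O)OC(C)(C)C)c(O)c1OC
A8 | alternative 3 | benzyl {(3E)-4-[5,7-dihydroxy-2-(4-hydroxyphenyl)-6-methoxy-4-oxo-4H-chromen-8-yl]but-3-en-1-yl}carbamate | COc1c(O)c(/C=C/CCNC(=O)OCc2ccccc2)c2oc(-c3ccc(O)cc3)cc(=O)c2c1O
A9 | alternative 3 | benzyl (2R)-2-[5,7-dihydroxy-2-(4-hydroxyphenyl)-6-methoxy-4-oxo-4H-chromen-8-yl]pyrrolidine-1-carboxylate | COc1c(O)c([C@H]2CCCN2C(=O)OCc2ccccc2)c2oc(-c3ccc(O)cc3)cc(=O)c2c1O
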